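**Retrosynthetic overview**

1. Numbering used below (elemane): ring carbons C5–C10 (C10 quaternary, bearing methyl and the C1=C2 vinyl), the C4(=C3)–C15 2-propenyl unit on C5, C6 carbinol, C9 acyloxy, lactone O–C8 and C7–C11(=C13)–C12(=O).
2. Target 34 ⇐ bis-silyl ether 33 ⇐ acyclic allenyl aldehyde 31 + CO by a hetero-Pauson–Khand [2+2+1]. The enabling feature is the cis-fused α-methylene-γ-butyrolactone on the cyclohexane (O–C8H–C7H–C11(=CH2)–C12=O), which is the retron of a C8 formyl group, a C7=C11=CH2 allene and carbon monoxide.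
3. Ring order: no ring of the target exists before the key step; C7–C8 closes the cyclohexane and C11–C12 (then O–C12) closes the lactone in the same operation.
4. 31 ⇐ allenol 23 (Crabbé homologation) ⇐ propargylic alcohol 20 ⇐ aldehyde 18 (Felkin–Anh ethynylation sets C6); the C9 isobutyrate and C8 aldehyde come from a terminal acetonide.
5. The C10/C5 pair flanked by vinyl and 2-propenyl groups (a 1,5-diene) ⇐ enantiocontrolled Ireland–Claisen rearrangement of allyl ester 14 (acid part from itaconic anhydride); C9 comes from methyl (S)-isopropylideneglycerate 1.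

Key step: step 16

Assumption: the chiral bromoborane controller of step 7 is drawn as its (R,R) enantiomer, taken to be the one whose facial preference matches that of the substrate; if the sense proves opposite, the (S,S) reagent is used with no other change.

**Route**

Step 1
Reactants: 1 methyl (4S)-2,2-dimethyl-1,3-dioxolane-4-carboxylate; 2 N,O-dimethylhydroxylamine hydrochloride
Product: 3 Weinreb amide of the glycerate acetonide
Conditions: i-PrMgCl (3 equiv), THF, −20 °C
Reagents that add atoms: N,O-dimethylhydroxylamine hydrochloride, Cl.CNOC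
Why: Aminolysis of the ester by the magnesium amide (Weinreb amide formation) runs at low temperature without enolising the α-alkoxy stereocentre, which is carried through unchanged.

Step 2
Reactants: 3 Weinreb amide; 4 methylmagnesium bromide
Product: 5 methyl ketone 1-[(4S)-2,2-dimethyl-1,3-dioxolan-4-yl]ethan-1-one
Conditions: MeMgBr, THF, 0 °C; aq. NH4Cl
Reagents that add atoms: methylmagnesium bromide, C[Mg]Br
Why: Grignard addition to a Weinreb amide stops at the chelated tetrahedral intermediate, so the ketone should form without over-addition or epimerisation.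

Step 3
Reactants: 5 methyl ketone; 6 ethyl (triphenylphosphoranylidene)acetate
Product: 7 (E)-enoate
Conditions: toluene, 80 °C (no base); chromatography to remove the minor Z isomer
Reagents that add atoms: ethyl (triphenylphosphoranylidene)acetate, CCOC(=O)C=P(c1ccccc1)(c1ccccc1)c1ccccc1
Why: Wittig olefination with a stabilised ylide in an aprotic solvent should give mainly the (E)-trisubstituted enoate (dioxolanyl trans to the ester) and, being base-free, leaves the α-alkoxy centre intact.

Step 4
Reactants: 7 (E)-enoate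
Product: 8 (E)-allylic alcohol
Conditions: DIBAL-H (2.2 equiv), CH2Cl2, −78 °C; Rochelle salt
Reagents that add atoms: none
Why: DIBAL 1,2-reduction of an α,β-unsaturated ester gives the allylic alcohol with retention of alkene geometry.

Step 5
Reactants: 8 (E)-allylic alcohol; 9 itaconic anhydride
Product: 10 allyl hydrogen itaconate (ester at the CH2–CO end)
Conditions: toluene, 65 °C, no amine base
Reagents that add atoms: itaconic anhydride, C=C1CC(=O)OC1=O
Why: Alcoholysis of itaconic anhydride takes place at the non-conjugated, more electrophilic carbonyl, which esterifies the CH2–CO terminus and leaves the acrylic acid free; amines are avoided because they isomerise the anhydride.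

Step 6
Reactants: 10 allyl hydrogen itaconate; 11 tert-butyl(chloro)diphenylsilane
Product: 14 silyl-protected allyl ester, via mixed carbonic anhydride 12 (not isolated), via hydroxy ester 13 (not isolated)
Conditions: i-BuOCOCl, N-methylmorpholine, THF, −15 °C; NaBH4, H2O, 0 °C; crude alcohol then TBDPSCl, imidazole, CH2Cl2, 0 °C
Reagents that add atoms: tert-butyl(chloro)diphenylsilane, CC(C)(C)[Si](Cl)(c1ccccc1)c1ccccc1
Why: Mixed-anhydride activation followed by borohydride reduction converts the carboxylic acid into the allylic alcohol in the presence of the ester, and immediate silylation of the crude γ-hydroxy ester forestalls lactonisation.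

Step 7
Reactants: 14 silyl-protected allyl ester
Product: 16 (2S,3S)-pent-4-enoic acid carrying the new C5 and C10 centres, via boron ketene acetal 15 (not isolated)
Conditions: (R,R)-2-bromo-1,3-bis[3,5-bis(trifluoromethyl)phenylsulfonyl]-4,5-diphenyl-1,3,2-diazaborolidine (1.3 equiv), Et3N, toluene–hexane, −78 °C; then −20 → 4 °C; aqueous work-up
Reagents that add atoms: none
Why: In this enantiocontrolled Ireland–Claisen rearrangement the E(O)-boron ketene acetal and the (E)-alkene react through a chair transition state, which fixes the relative configuration of quaternary C10 and tertiary C5 (2-propenyl branch axial, dioxolanyl equatorial), while the C2-symmetric boron controller, reinforced by the substrate's preference for C–C bond formation anti to the dioxolane C–O bond, selects the face.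

Step 8
Reactants: 16 pent-4-enoic acid
Product: 17 primary alcohol
Conditions: LiAlH4, Et2O, 0 °C → rt
Reagents that add atoms: none
Why: Hydride reduction of the hindered acid gives the primary alcohol; the silyl ether, the acetal and the isolated alkenes are inert.

Step 9
Reactants: 17 primary alcohol
Product: 18 β,γ-unsaturated aldehyde
Conditions: Dess–Martin periodinane, NaHCO3, CH2Cl2, 0 °C; used at once
Reagents that add atoms: none
Why: Dess–Martin oxidation under buffered, non-basic conditions should give the aldehyde without epimerising or conjugating the α-centre.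

Step 10
Reactants: 18 aldehyde; 19 ethynylmagnesium bromide
Product: 20 (3R)-propargylic alcohol
Conditions: HC≡CMgBr, THF, −78 → −20 °C; aq. NH4Cl
Reagents that add atoms: ethynylmagnesium bromide, C#C[Mg]Br
Why: In this Felkin–Anh addition the quaternary carbon is the large group anti to the incoming acetylide, which places the new hydroxyl syn to the 2-propenyl branch and so sets C6 in the configuration of the target.

Step 11
Reactants: 20 propargylic alcohol; 21 formaldehyde (as paraformaldehyde)
Product: 23 allenol, via Mannich base 22 (not isolated)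
Conditions: (CH2O)n, CuI (0.5 equiv), Cy2NH, 1,4-dioxane, reflux
Reagents that add atoms: formaldehyde (paraformaldehyde), C=O
Why: In the Crabbé homologation a Mannich reaction at the alkyne terminus is followed by copper-mediated 1,5-hydride transfer, which turns the terminal alkyne into the terminal allene; the reaction is established for free propargylic alcohols and does not touch the carbinol centre.

Step 12
Reactants: 23 allenol; 24 tert-butyldimethylsilyl triflate
Product: 25 allenyl carbinol TBS ether
Conditions: TBSOTf, 2,6-lutidine, CH2Cl2, −78 → 0 °C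
Reagents that add atoms: tert-butyldimethylsilyl trifluoromethanesulfonate, CC(C)(C)[Si](C)(C)OS(=O)(=O)C(F)(F)F
Why: Silyl triflate silylation protects the hindered secondary carbinol that lesser silylating agents would not reach.

Step 13
Reactants: 25 TBS ether
Product: 26 terminal 1,2-diol
Conditions: PPTS (0.3 equiv), MeOH, 45 °C
Reagents that add atoms: none
Why: Acid-catalysed transketalisation removes the terminal acetonide, whereas the secondary TBS and primary TBDPS ethers solvolyse far more slowly.

Step 14
Reactants: 26 diol; 27 chlorotriethylsilane; 28 2-methylpropanoyl chloride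
Product: 30 C9 isobutyrate C8 triethylsilyl ether, via triethylsilyl ether 29 (not isolated)
Conditions: Et3SiCl (1.05 equiv), Et3N, DMAP (cat.), CH2Cl2, −78 °C; then i-PrCOCl, Et3N, DMAP, 0 °C → rt
Reagents that add atoms: chlorotriethylsilane, CC[Si](Cl)(CC)CC; 2-methylpropanoyl chloride, CC(C)C(=O)Cl
Why: The primary hydroxyl is silylated selectively at low temperature and the remaining neopentyl secondary alcohol is then acylated under DMAP catalysis, so a free primary alcohol never sits next to the ester and acyl migration is excluded.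

Step 15
Reactants: 30 isobutyrate triethylsilyl ether
Product: 31 allenyl α-acyloxy aldehyde
Conditions: (COCl)2, DMSO, CH2Cl2, −78 → −40 °C; Et3N, −78 → −20 °C; pH 7 buffer
Reagents that add atoms: none
Why: Swern conditions cleave and oxidise a primary triethylsilyl ether directly while secondary and bulkier silyl ethers persist, which gives the aldehyde without passing through the migration-prone hydroxy ester.

Step 16
Reactants: 31 allenyl aldehyde; 32 carbon monoxide
Product: 33 cis-fused α-methylene-γ-butyrolactone (bis-silyl ether of the target)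
Conditions: Ru3(CO)12 (5 mol%), CO (20 atm), 1,4-dioxane, 120 °C
Reagents that add atoms: carbon monoxide, [C-]#[O+]
Why: Ru(0) binds the formyl group (C8=O) and the internal allene π-bond (C7=C11), oxidative cyclisation forms the C7–C8 bond and an oxaruthenacyclopentane, CO insertion into the Ru–C11 bond forms C11–C12 and reductive elimination closes O–C12, so this hetero-Pauson–Khand [2+2+1] builds the cyclohexane and the α-methylene lactone in one operation. The closest known reaction is the Ru3(CO)12-catalysed (or Mo(CO)6-mediated) cyclocarbonylation of allenyl aldehydes to cis-fused bicyclic α-methylene-γ-butyrolactones. The carbocycle closes in a 6-exo sense onto the proximal allene carbon and the lactone closes by carbonylative contraction of the five-membered metallacycle. C7 and C8 are the new stereocentres: the cis ring fusion is dictated by the metallacycle, and its sense by a chair transition state in which the C5 branch, C6–OTBS, the C9 acyloxy group and the allene are all equatorial and only the formyl oxygen is axial (an axial allene would force the C6–H into the disfavoured anti arrangement to the π-bond). The step needs selection of the internal allene π-bond over the terminal one and over the vinyl and 2-propenyl groups, which the six-membered tether secures (the terminal bond would need a seven-membered ring, and isolated alkenes do not enter this cycle), and it needs the aldehyde to survive, which the CO pressure (against decarbonylation) and the quaternary neighbour support.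

Step 17
Reactants: 33 bis-silyl ether
Product: 34 CNP0298885.1 (target)
Conditions: HF·pyridine, pyridine/THF, 0 °C → rt
Reagents that add atoms: none
Why: Acidic fluoride removes the secondary TBS and primary TBDPS ethers and spares the α-methylene lactone, the isobutyrate and the allylic alcohol, which basic fluoride sources could attack or translactonise.

**Compound list**

1 | methyl (4S)-2,2-dimethyl-1,3-dioxolane-4-carboxylate | COC(=O)[C@@H]1COC(C)(C)O1 | starting material
2 | N,O-dimethylhydroxylamine hydrochloride | Cl.CNOC | starting material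
3 | (4S)-N-methoxy-N,2,2-trimethyl-1,3-dioxolane-4-carboxamide | CON(C)C(=O)[C@@H]1COC(C)(C)O1 | intermediate
4 | methylmagnesium bromide | C[Mg]Br | starting material
5 | 1-[(4S)-2,2-dimethyl-1,3-dioxolan-4-yl]ethan-1-one | CC(=O)[C@@H]1COC(C)(C)O1 | intermediate
6 | ethyl (triphenylphosphoranylidene)acetate | CCOC(=O)C=P(c1ccccc1)(c1ccccc1)c1ccccc1 | starting material
7 | ethyl (2E)-3-[(4R)-2,2-dimethyl-1,3-dioxolan-4-yl]but-2-enoate | CCOC(=O)/C=C(\C)[C@@H]1COC(C)(C)O1 | intermediate
8 | (2E)-3-[(4R)-2,2-dimethyl-1,3-dioxolan-4-yl]but-2-en-1-ol | C/C(=C\CO)[C@@H]1COC(C)(C)O1 | intermediate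
9 | itaconic anhydride (3-methylideneoxolane-2,5-dione) | C=C1CC(=O)OC1=O | starting material
10 | 4-{[(2E)-3-[(4R)-2,2-dimethyl-1,3-dioxolan-4-yl]but-2-en-1-yl]oxy}-2-methylidene-4-oxobutanoic acid | C/C(=C\COC(=O)CC(=C)C(=O)O)[C@@H]1COC(C)(C)O1 | intermediate
11 | tert-butyl(chloro)diphenylsilane | CC(C)(C)[Si](Cl)(c1ccccc1)c1ccccc1 | starting material
12 | mixed anhydride of 10 with isobutyl hydrogen carbonate | C/C(=C\COC(=O)CC(=C)C(=O)OC(=O)OCC(C)C)[C@@H]1COC(C)(C)O1 | intermediate
13 | (2E)-3-[(4R)-2,2-dimethyl-1,3-dioxolan-4-yl]but-2-en-1-yl 3-(hydroxymethyl)but-3-enoate | C/C(=C\COC(=O)CC(=C)CO)[C@@H]1COC(C)(C)O1 | intermediate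
14 | (2E)-3-[(4R)-2,2-dimethyl-1,3-dioxolan-4-yl]but-2-en-1-yl 3-({[tert-butyl(diphenyl)silyl]oxy}methyl)but-3-enoate | C/C(=C\COC(=O)CC(=C)CO[Si](c1ccccc1)(c1ccccc1)C(C)(C)C)[C@@H]1COC(C)(C)O1 | intermediate
15 | E(O)-boron ketene acetal of 14, boron carried in the (4R,5R)-1,3-bis{[3,5-bis(trifluoromethyl)phenyl]sulfonyl}-4,5-diphenyl-1,3,2-diazaborolidine | C/C(=C\CO/C(OB2N(S(=O)(=O)c3cc(C(F)(F)F)cc(C(F)(F)F)c3)[C@H](c3ccccc3)[C@@H](c3ccccc3)N2S(=O)(=O)c2cc(C(F)(F)F)cc(C(F)(F)F)c2)=C\C(=C)CO[Si](c2ccccc2)(c2ccccc2)C(C)(C)C)[C@@H]1COC(C)(C)O1 | intermediate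
16 | (2S,3S)-2-(3-{[tert-butyl(diphenyl)silyl]oxy}prop-1-en-2-yl)-3-[(4R)-2,2-dimethyl-1,3-dioxolan-4-yl]-3-methylpent-4-enoic acid | C=C[C@@]([C@@H]1COC(C)(C)O1)(C)[C@H](C(=C)CO[Si](c1ccccc1)(c1ccccc1)C(C)(C)C)C(=O)O | intermediate
17 | (2S,3S)-2-(3-{[tert-butyl(diphenyl)silyl]oxy}prop-1-en-2-yl)-3-[(4R)-2,2-dimethyl-1,3-dioxolan-4-yl]-3-methylpent-4-en-1-ol | C=C[C@@]([C@@H]1COC(C)(C)O1)(C)[C@H](C(=C)CO[Si](c1ccccc1)(c1ccccc1)C(C)(C)C)CO | intermediate
18 | (2S,3S)-2-(3-{[tert-butyl(diphenyl)silyl]oxy}prop-1-en-2-yl)-3-[(4R)-2,2-dimethyl-1,3-dioxolan-4-yl]-3-methylpent-4-enal | C=C[C@@]([C@@H]1COC(C)(C)O1)(C)[C@H](C(=C)CO[Si](c1ccccc1)(c1ccccc1)C(C)(C)C)C=O | intermediate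
19 | ethynylmagnesium bromide | C#C[Mg]Br | starting material
20 | (3R,4S,5S)-4-(3-{[tert-butyl(diphenyl)silyl]oxy}prop-1-en-2-yl)-5-[(4R)-2,2-dimethyl-1,3-dioxolan-4-yl]-5-methylhept-6-en-1-yn-3-ol | C=C[C@@]([C@@H]1COC(C)(C)O1)(C)[C@H](C(=C)CO[Si](c1ccccc1)(c1ccccc1)C(C)(C)C)[C@@H](O)C#C | intermediate
21 | formaldehyde (used as paraformaldehyde) | C=O | starting material
22 | (4R,5S,6S)-1-(dicyclohexylamino)-5-(3-{[tert-butyl(diphenyl)silyl]oxy}prop-1-en-2-yl)-6-[(4R)-2,2-dimethyl-1,3-dioxolan-4-yl]-6-methyloct-7-en-2-yn-4-ol | C=C[C@@]([C@@H]1COC(C)(C)O1)(C)[C@H](C(=C)CO[Si](c1ccccc1)(c1ccccc1)C(C)(C)C)[C@@H](O)C#CCN(C1CCCCC1)C1CCCCC1 | intermediate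
23 | (4S,5S,6S)-5-(3-{[tert-butyl(diphenyl)silyl]oxy}prop-1-en-2-yl)-6-[(4R)-2,2-dimethyl-1,3-dioxolan-4-yl]-6-methylocta-1,2,7-trien-4-ol | C=C[C@@]([C@@H]1COC(C)(C)O1)(C)[C@H](C(=C)CO[Si](c1ccccc1)(c1ccccc1)C(C)(C)C)[C@@H](O)C=C=C | intermediate
24 | tert-butyldimethylsilyl trifluoromethanesulfonate | CC(C)(C)[Si](C)(C)OS(=O)(=O)C(F)(F)F | starting material
25 | tert-butyl(dimethyl)silyl ether of 23 (4S,5S,6S; dioxolane 4R) | C=C[C@@]([C@@H]1COC(C)(C)O1)(C)[C@H](C(=C)CO[Si](c1ccccc1)(c1ccccc1)C(C)(C)C)[C@@H](O[Si](C)(C)C(C)(C)C)C=C=C | intermediate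
26 | (2R,3S,4S,5S)-5-{[tert-butyl(dimethyl)silyl]oxy}-4-(3-{[tert-butyl(diphenyl)silyl]oxy}prop-1-en-2-yl)-3-ethenyl-3-methylocta-6,7-diene-1,2-diol | C=C[C@@]([C@@H](O)CO)(C)[C@H](C(=C)CO[Si](c1ccccc1)(c1ccccc1)C(C)(C)C)[C@@H](O[Si](C)(C)C(C)(C)C)C=C=C | intermediate
27 | chlorotriethylsilane | CC[Si](Cl)(CC)CC | starting material
28 | 2-methylpropanoyl chloride | CC(C)C(=O)Cl | starting material
29 | 1-O-triethylsilyl ether of diol 26 (2R,3S,4S,5S) | C=C[C@@]([C@@H](O)CO[Si](CC)(CC)CC)(C)[C@H](C(=C)CO[Si](c1ccccc1)(c1ccccc1)C(C)(C)C)[C@@H](O[Si](C)(C)C(C)(C)C)C=C=C | intermediate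
30 | (2R,3S,4S,5S)-5-{[tert-butyl(dimethyl)silyl]oxy}-4-(3-{[tert-butyl(diphenyl)silyl]oxy}prop-1-en-2-yl)-3-ethenyl-3-methyl-1-[(triethylsilyl)oxy]octa-6,7-dien-2-yl 2-methylpropanoate | C=C[C@@]([C@@H](OC(=O)C(C)C)CO[Si](CC)(CC)CC)(C)[C@H](C(=C)CO[Si](c1ccccc1)(c1ccccc1)C(C)(C)C)[C@@H](O[Si](C)(C)C(C)(C)C)C=C=C | intermediate
31 | (2R,3S,4S,5S)-5-{[tert-butyl(dimethyl)silyl]oxy}-4-(3-{[tert-butyl(diphenyl)silyl]oxy}prop-1-en-2-yl)-3-ethenyl-3-methyl-1-oxoocta-6,7-dien-2-yl 2-methylpropanoate | C=C[C@@]([C@@H](OC(=O)C(C)C)C=O)(C)[C@H](C(=C)CO[Si](c1ccccc1)(c1ccccc1)C(C)(C)C)[C@@H](O[Si](C)(C)C(C)(C)C)C=C=C | intermediate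
32 | carbon monoxide | [C-]#[O+] | starting material
33 | (3aR,4R,5S,6S,7R,7aS)-4-{[tert-butyl(dimethyl)silyl]oxy}-5-(3-{[tert-butyl(diphenyl)silyl]oxy}prop-1-en-2-yl)-6-ethenyl-6-methyl-3-methylidene-2-oxooctahydro-1-benzofuran-7-yl 2-methylpropanoate | C=C[C@@]1(C)[C@H](C(=C)CO[Si](c3ccccc3)(c3ccccc3)C(C)(C)C)[C@@H](O[Si](C)(C)C(C)(C)C)[C@@H]2C(=C)C(=O)O[C@@H]2[C@@H]1OC(=O)C(C)C | intermediate
34 | (3aS,4R,5S,6S,7R,7aS)-6-ethenyl-4-hydroxy-5-(3-hydroxyprop-1-en-2-yl)-6-methyl-3-methylidene-2-oxooctahydro-1-benzofuran-7-yl 2-methylpropanoate (CNP0298885.1) | C=C[C@@]1(C)[C@H](C(=C)CO)[C@@H](O)[C@@H]2C(=C)C(=O)O[C@@H]2[C@@H]1OC(=O)C(C)C | target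

**Step count and risks**

Total step count: 17. Longest linear sequence: 17 steps (from 1).

Steps most likely to fail:

1. Step 16 (hetero-Pauson–Khand cyclocarbonylation).
   - What may go wrong: facial selection between the two cis-fused lactones may be poor, because the competing chair (allene axial, formyl oxygen equatorial) avoids the 1,3-diaxial contact between the forming C8–O bond and the C10 methyl group.
   - At 120 °C the activated aldehyde may also undergo a thermal carbonyl-ene reaction with the 2-propenyl unit, or be decarbonylated.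
   - Fallback: a stepwise closure at room temperature that sets out from aldehyde 31 and returns at lactone 33. Palladium-catalysed distannylation of the allene with in-situ intramolecular allylstannane addition to the aldehyde (Bu3Sn–SnBu3, allylpalladium chloride dimer cat., THF, rt) should give the cis-hydroxy vinylstannane F1. Iododestannylation (I2, CH2Cl2, 0 °C) should give the cis-hydroxy vinyl iodide F2. Palladium-catalysed carbonylative lactonisation (Pd(PPh3)4, CO 1 atm, i-Pr2NEt, MeCN, 50 °C) then closes the α-methylene lactone to 33.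

2. Step 7 (enantiocontrolled Ireland–Claisen rearrangement).
   - What may go wrong: the Lewis-acidic bromoborane may open the acetonide before enolisation is complete, the slow rearrangement of the boron ketene acetal may stall, or the facial bias may be insufficient when reagent and substrate preferences do not reinforce each other.
   - Fallback: substrate control by allylic 1,3-strain in the (Z)-olefin series with lithium/silicon chemistry only, setting out from ketone 5 and returning at acid 16.
   - Wittig olefination of 5 with 6 in methanol at 0 °C (Z-selective for α-alkoxy carbonyl compounds) should give the (Z)-enoate F3, and DIBAL reduction the (Z)-allylic alcohol F4.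
   - Opening of itaconic anhydride should give the (Z)-half ester F5, mixed-anhydride/NaBH4 reduction the (Z)-hydroxy ester F6, and silylation with 11 the (Z)-silyl-protected ester F7.
   - Enolisation with LDA in THF/DMPU at −78 °C and trapping with Me3SiCl should give the Z(O)-silyl ketene acetal F8, which on warming rearranges through a chair to 16 after hydrolysis. The (Z)-alkene with the Z(O)-ketene acetal gives the same relative configuration at C5/C10, and 1,3-strain holds the C9–H in the alkene plane so that the new bond forms anti to the C9–O bond.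

3. Step 10 (ethynylation of aldehyde 18).
   - What may go wrong: Felkin–Anh selectivity may be incomplete, and the basic acetylide may epimerise the α-centre or move the double bond into conjugation.
   - Fallback: redox correction under reagent control, setting out from aldehyde 18 and returning at propargylic alcohol 20. The addition is run without regard to selectivity (CeCl3-modified acetylide to suppress enolisation), the carbinol mixture is oxidised with Dess–Martin periodinane to the ynone F9, and F9 is reduced by Noyori transfer hydrogenation ((R,R)-TsDPEN–Ru(p-cymene), i-PrOH, base-free; catalyst enantiomer chosen for the 3R carbinol) to 20.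

**Further compounds**

F1 | step 16 | cis-hydroxy vinylstannane: cyclohexanol from C7–C8 closure, C8–OH cis to the 1-(tributylstannyl)ethenyl group on C7, other centres and protecting groups as in 33 | C=C[C@@]1(C)[C@H](C(=C)CO[Si](c2ccccc2)(c2ccccc2)C(C)(C)C)[C@@H](O[Si](C)(C)C(C)(C)C)[C@H](C(=C)[Sn](CCCC)(CCCC)CCCC)[C@H](O)[C@@H]1OC(=O)C(C)C
F2 | step 16 | cis-hydroxy vinyl iodide: as F1 with a 1-iodoethenyl group on C7 | C=C[C@@]1(C)[C@H](C(=C)CO[Si](c2ccccc2)(c2ccccc2)C(C)(C)C)[C@@H](O[Si](C)(C)C(C)(C)C)[C@H](C(=C)I)[C@H](O)[C@@H]1OC(=O)C(C)C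
F3 | step 7 | ethyl (2Z)-3-[(4R)-2,2-dimethyl-1,3-dioxolan-4-yl]but-2-enoate | CCOC(=O)/C=C(/C)[C@@H]1COC(C)(C)O1
F4 | step 7 | (2Z)-3-[(4R)-2,2-dimethyl-1,3-dioxolan-4-yl]but-2-en-1-ol | C/C(=C/CO)[C@@H]1COC(C)(C)O1
F5 | step 7 | 4-{[(2Z)-3-[(4R)-2,2-dimethyl-1,3-dioxolan-4-yl]but-2-en-1-yl]oxy}-2-methylidene-4-oxobutanoic acid | C/C(=C/COC(=O)CC(=C)C(=O)O)[C@@H]1COC(C)(C)O1
F6 | step 7 | (2Z)-3-[(4R)-2,2-dimethyl-1,3-dioxolan-4-yl]but-2-en-1-yl 3-(hydroxymethyl)but-3-enoate | C/C(=C/COC(=O)CC(=C)CO)[C@@H]1COC(C)(C)O1
F7 | step 7 | (2Z)-3-[(4R)-2,2-dimethyl-1,3-dioxolan-4-yl]but-2-en-1-yl 3-({[tert-butyl(diphenyl)silyl]oxy}methyl)but-3-enoate | C/C(=C/COC(=O)CC(=C)CO[Si](c1ccccc1)(c1ccccc1)C(C)(C)C)[C@@H]1COC(C)(C)O1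
F8 | step 7 | Z(O)-trimethylsilyl ketene acetal of F7 | C/C(=C/CO/C(O[Si](C)(C)C)=C/C(=C)CO[Si](c1ccccc1)(c1ccccc1)C(C)(C)C)[C@@H]1COC(C)(C)O1
F9 | step 10 | (4S,5S)-4-(3-{[tert-butyl(diphenyl)silyl]oxy}prop-1-en-2-yl)-5-[(4R)-2,2-dimethyl-1,3-dioxolan-4-yl]-5-methylhept-6-en-1-yn-3-one | C=C[C@@]([C@@H]1COC(C)(C)O1)(C)[C@H](C(=C)CO[Si](c1ccccc1)(c1ccccc1)C(C)(C)C)C(=O)C#C
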